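The data stem from a simulated flask for substances that don't exist.

**Target so far.** The target in the zeta flask was read at 15.8% of the solid substrate charged after 3.00 min, and stirring continues to 25 min.

in all of them: solid substrate 0.19 M
- zeta: reagent 0.171 M; the very flask that is asked about, followed so far
- epsilon: reagent 0.34 M; run made earlier
- flask: reagent 0.171 M; time 25 min

| run | time / min | target / % | solid product / % |
|---|---|---|---|
| zeta | 0.500 | 1.1 | 0 |
| zeta | 1.00 | 3.8 | 0.3 |
| zeta | 1.50 | 6.1 | 0 |
| zeta | 2.00 | 9.8 | 0 |
| zeta | 2.50 | 12.4 | 0 |
| zeta | 3.00 | 15.8 | 0.7 |
| epsilon | 1.50 | 11.9 | 0.4 |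
| epsilon | 5.00 | 46.5 | 0.1 |
| epsilon | 8.00 | 65.7 | 0 |
| epsilon | 15.0 | 81.1 | 0 |
| epsilon | 20.0 | 85.8 | 3.8 |
| epsilon | 25.0 | 88.7 | 9.4 |

(scatter of a reading: 0.3 percentage points)

- amount of target and solid product and idle adduct together at 25 min, in percent of the solid substrate charged
- concentration of dissolved substrate in solution at 25 min, in percent of saturation

**Reading the rate.** At 1.50 min the epsilon run holds 11.9% of target against 6.1% in zeta, a factor 1.95 for a factor 1.99 in reagent, so the early rate follows the reagent. The reagent charge divided by the early rate of target formation gives 17.1 min in zeta. This is the reagent clock, and epsilon gives a close 19.2 min.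

**Own reckoning.** At 0.900 equivalents the reagent is the limiting reagent. If each target takes one reagent, the reagent falls pseudo-first-order on this clock, and this note expects 69.2% of the solid substrate charged at 25 min, with 23.2% of the reagent's own charge free. The charges stay untouched, since the zeta clock was read at these charges.

**The forecast.** It says 74% for the sum and 85% of saturation, higher on the sum than this note, from “about 85% of reagent consumed at most”.

**The result.** The flask gives 55.9% for the sum and 87.6% of saturation.

    dissolved substrate + reagent → target (k = 1.40 M⁻¹ min⁻¹)
    2 dissolved substrate → side product (k = 0.0280 M⁻¹ min⁻¹)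
    reagent + target ⇌ idle adduct, settled at all times (K = 210 M⁻¹)
    solid product ⇌ target, rate k4*(cs4 - [target]) while solid is left; crystals form when [target] > cs4 (solubility = 16.0 mM, k = 2.20 min⁻¹)
    2 solid substrate → homo dimer (k = 3.40 × 10⁻⁴ M⁻¹ min⁻¹)
    solid substrate ⇌ dissolved substrate, rate k6*(cs6 - [dissolved substrate]) while solid is left; crystals form when [dissolved substrate] > cs6 (solubility = 0.0860 M, k = 0.940 min⁻¹)

**Not at rest.** The flask's sum at 25 min lies below the clock's 69.2%, and its free reagent stands at 8.20% of its own charge against 23.2%, while idle adduct, 26.7% of the solid substrate charged, holds a second reagent on each of its targets. For a neighbour flask with 0.29 M of reagent the clock gives 117%, beyond the solid substrate charged, and that neighbour gives 81.7%. Ten times as long, at 250 min, the flask's sum reaches 84.2%, idle adduct falls to 4.44%, and solid product rises from 20.1% to 71.4%.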